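**Retrosynthetic overview**
1. Lepadin H ⇒ removal of N-Boc and O-TBS ⇒ the C3–O ester bond is made with inversion (Mitsunobu) from the all-cis N-Boc decahydroquinolin-3-ol 13 and dienoic acid 17 (hexenal + malonic acid).
2. 13 ⇒ all-cis hydrogenation of the benzene ring of tetrahydroquinoline 12; the face is fixed by the C2 methyl group.
3. 12 ⇒ B-alkyl Suzuki coupling of aryl bromide 9 with alkene 4, made from (R)-2-propyloxirane and allylmagnesium bromide.
4. 9 ⇒ one-pot C–N annulation/asymmetric transfer hydrogenation of 2-amino-6-bromobenzaldehyde with acetoxyacetone, which sets C2 and C3.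
5. Ring order: the benzene ring is present from the start, the nitrogen ring is closed in step 3, and the carbocycle is saturated in step 6.

Assumption: 2-amino-6-bromobenzaldehyde, (R)-2-propyloxirane, acetoxyacetone and the chiral phosphoric acid are bought as catalogue items.

**Step 1**
Reactants: 1 (R)-2-propyloxirane; 2 allylmagnesium bromide
Product: 3 (R)-oct-7-en-4-ol
Conditions: CuI (5 mol%), THF, −30 to 0 °C; aqueous work-up
Reagents that add atoms: none
Why: Copper-catalysed Grignard opening of the terminal epoxide (SN2 at the unsubstituted carbon) leaves the C–O stereocentre of 1 untouched, so the (R) carbinol that becomes C5' comes from the chiral pool.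

**Step 2**
Reactants: 3 (R)-oct-7-en-4-ol
Product: 4 (R)-tert-butyldimethyl(oct-7-en-4-yloxy)silane
Conditions: TBSCl, imidazole, DMF, rt
Reagents that add atoms: tert-butyldimethylsilyl chloride (TBSCl), CC(C)(C)[Si](C)(C)Cl
Why: Imidazole-mediated silylation masks the side-chain alcohol so that only the ring hydroxyl is free in the later esterification.

**Step 3**
Reactants: 5 2-amino-6-bromobenzaldehyde; 6 2-oxopropyl acetate (acetoxyacetone)
Product: 8 (2S,3S)-5-bromo-2-methyl-1,2,3,4-tetrahydroquinolin-3-yl acetate, via quinolinyl acetate 7 (not isolated)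
Conditions: Mg(OTf)2 (10 mol%), (S)-3,3'-bis(2,4,6-triisopropylphenyl)-1,1'-binaphthyl-2,2'-diyl hydrogen phosphate (5 mol%), 5 Å MS, toluene, 60 °C; then Hantzsch ester (diethyl 2,6-dimethyl-1,4-dihydropyridine-3,5-dicarboxylate, 2.4 equiv), 35 °C
Reagents that add atoms: none
Why: Proposed new method: an α-acyloxy ketone has not been used as the partner in a relay Friedländer annulation/asymmetric transfer hydrogenation. Acid-promoted condensation (imine, enamine at the more acidic CH2OAc carbon, cyclodehydration) forms the N1–C2 bond and the pyridine ring of 7. The phosphate-bound quinolinium then takes hydride at C4, and the resulting enamine/enol acetate is protonated at C3 to two rapidly interconverting iminium epimers (dynamic kinetic resolution). The chiral phosphate steers the last hydride to the C2 face anti to the pseudoaxial acetoxy group, giving the cis (2S,3S) product; the sense of induction is assigned by analogy with 2-alkylquinolines, and the antipodal acid is equally available. The closest known reaction types are the relay Friedländer condensation/chiral phosphoric acid transfer hydrogenation with simple ketones and the cis-selective asymmetric reduction of 2,3-dialkylquinolines.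

**Step 4**
Reactants: 8 (2S,3S)-5-bromo-2-methyl-1,2,3,4-tetrahydroquinolin-3-yl acetate
Product: 9 tert-butyl (2S,3S)-3-acetoxy-5-bromo-2-methyl-3,4-dihydroquinoline-1(2H)-carboxylate
Conditions: Boc2O, 4-(dimethylamino)pyridine (0.2 equiv), MeCN, 60 °C
Reagents that add atoms: di-tert-butyl dicarbonate (Boc2O), CC(C)(C)OC(=O)OC(=O)OC(C)(C)C
Why: Carbamate formation (Boc protection) on the anilinic N–H proceeds under nucleophilic catalysis while the acetate keeps O3 from reacting, and the Boc group later forces the C2 methyl pseudoaxial.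

**Step 5**
Reactants: 4 (R)-tert-butyldimethyl(oct-7-en-4-yloxy)silane; 9 tert-butyl (2S,3S)-3-acetoxy-5-bromo-2-methyl-3,4-dihydroquinoline-1(2H)-carboxylate
Product: 12 tert-butyl (2S,3S)-5-[(5R)-5-(tert-butyldimethylsilyloxy)octyl]-3-hydroxy-2-methyl-3,4-dihydroquinoline-1(2H)-carboxylate, via alkylborane 10 (not isolated), via coupled acetate 11 (not isolated)
Conditions: 4, 9-BBN, THF, 0 °C to rt; then 9, Pd(dppf)Cl2 (3 mol%), K3PO4 (3 equiv), THF/H2O, 60 °C; then MeOH, 40 °C
Reagents that add atoms: none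
Why: Anti-Markovnikov hydroboration followed by B-alkyl Suzuki–Miyaura coupling forms the C5–C1' bond without touching any stereocentre, and the basic methanolic finish removes the acetate by transesterification.

**Step 6**
Reactants: 12 tert-butyl (2S,3S)-5-[(5R)-5-(tert-butyldimethylsilyloxy)octyl]-3-hydroxy-2-methyl-3,4-dihydroquinoline-1(2H)-carboxylate
Product: 13 tert-butyl (2S,3S,4aS,5S,8aR)-5-[(5R)-5-(tert-butyldimethylsilyloxy)octyl]-3-hydroxy-2-methyloctahydroquinoline-1(2H)-carboxylate
Conditions: H2 (70 bar), Rh/Al2O3 (5 wt% Rh), i-PrOH, 60 °C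
Reagents that add atoms: none
Why: Heterogeneous arene hydrogenation over rhodium adds all hydrogens to one face (all-cis at C4a, C5 and C8a), and that face is the one opposite the C2 methyl, held pseudoaxial by allylic strain with the N-Boc group, so H4a, H5 and H8a end up cis to H2 and H3.

**Step 7**
Reactants: 14 (E)-hex-2-enal; 15 malonic acid
Product: 17 (2E,4E)-octa-2,4-dienoic acid, via alkylidenemalonic acid 16 (not isolated)
Conditions: pyridine, piperidine (cat.), 90 °C
Reagents that add atoms: none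
Why: Knoevenagel–Doebner condensation with decarboxylation gives the (2E,4E)-dienoic acid under thermodynamic control.

**Step 8**
Reactants: 13 tert-butyl (2S,3S,4aS,5S,8aR)-5-[(5R)-5-(tert-butyldimethylsilyloxy)octyl]-3-hydroxy-2-methyloctahydroquinoline-1(2H)-carboxylate; 17 (2E,4E)-octa-2,4-dienoic acid
Product: 18 tert-butyl (2S,3R,4aS,5S,8aR)-5-[(5R)-5-(tert-butyldimethylsilyloxy)octyl]-2-methyl-3-[(2E,4E)-octa-2,4-dienoyloxy]octahydroquinoline-1(2H)-carboxylate
Conditions: PPh3, DIAD, toluene, 0 °C to rt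
Reagents that add atoms: none
Why: Mitsunobu esterification forms the C3–O bond by SN2 displacement of the oxyphosphonium with inversion (3S to 3R); the equatorial leaving group has no antiperiplanar hydrogen for elimination and the N-Boc group prevents nitrogen participation.

**Step 9**
Reactants: 18 tert-butyl (2S,3R,4aS,5S,8aR)-5-[(5R)-5-(tert-butyldimethylsilyloxy)octyl]-2-methyl-3-[(2E,4E)-octa-2,4-dienoyloxy]octahydroquinoline-1(2H)-carboxylate
Product: 19 lepadin H
Conditions: TFA/CH2Cl2/H2O (10:10:1), 0 °C to rt; then aq NaHCO3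
Reagents that add atoms: none
Why: Acidolysis cleaves the tert-butyl carbamate and hydrolyses the secondary silyl ether in one operation while the dienoate ester and all stereocentres are stable to acid.

**Compound list**
1 | (R)-2-propyloxirane | CCC[C@@H]1CO1 | starting material
2 | allylmagnesium bromide | C=CC[Mg]Br | starting material
3 | (R)-oct-7-en-4-ol | C=CCC[C@H](O)CCC | intermediate
4 | (R)-tert-butyldimethyl(oct-7-en-4-yloxy)silane | C=CCC[C@H](O[Si](C)(C)C(C)(C)C)CCC | intermediate
5 | 2-amino-6-bromobenzaldehyde | Nc1cccc(Br)c1C=O | starting material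
6 | 2-oxopropyl acetate (acetoxyacetone) | CC(=O)COC(C)=O | starting material
7 | 5-bromo-2-methylquinolin-3-yl acetate | CC(=O)Oc1cc2c(Br)cccc2nc1C | intermediate
8 | (2S,3S)-5-bromo-2-methyl-1,2,3,4-tetrahydroquinolin-3-yl acetate | CC(=O)O[C@H]1Cc2c(Br)cccc2N[C@H]1C | intermediate
9 | tert-butyl (2S,3S)-3-acetoxy-5-bromo-2-methyl-3,4-dihydroquinoline-1(2H)-carboxylate | CC(=O)O[C@H]1Cc2c(Br)cccc2N(C(=O)OC(C)(C)C)[C@H]1C | intermediate
10 | 9-[(5R)-5-(tert-butyldimethylsilyloxy)octyl]-9-borabicyclo[3.3.1]nonane | B1(CCCC[C@H](O[Si](C)(C)C(C)(C)C)CCC)C2CCCC1CCC2 | intermediate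
11 | tert-butyl (2S,3S)-3-acetoxy-5-[(5R)-5-(tert-butyldimethylsilyloxy)octyl]-2-methyl-3,4-dihydroquinoline-1(2H)-carboxylate | CC(=O)O[C@H]1Cc2c(CCCC[C@H](O[Si](C)(C)C(C)(C)C)CCC)cccc2N(C(=O)OC(C)(C)C)[C@H]1C | intermediate
12 | tert-butyl (2S,3S)-5-[(5R)-5-(tert-butyldimethylsilyloxy)octyl]-3-hydroxy-2-methyl-3,4-dihydroquinoline-1(2H)-carboxylate | O[C@H]1Cc2c(CCCC[C@H](O[Si](C)(C)C(C)(C)C)CCC)cccc2N(C(=O)OC(C)(C)C)[C@H]1C | intermediate
13 | tert-butyl (2S,3S,4aS,5S,8aR)-5-[(5R)-5-(tert-butyldimethylsilyloxy)octyl]-3-hydroxy-2-methyloctahydroquinoline-1(2H)-carboxylate | O[C@H]1C[C@H]2[C@@H](CCCC[C@H](O[Si](C)(C)C(C)(C)C)CCC)CCC[C@H]2N(C(=O)OC(C)(C)C)[C@H]1C | intermediate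
14 | (E)-hex-2-enal | CCC/C=C/C=O | starting material
15 | malonic acid | OC(=O)CC(=O)O | starting material
16 | 2-[(E)-hex-2-en-1-ylidene]malonic acid | CCC/C=C/C=C(C(=O)O)C(=O)O | intermediate
17 | (2E,4E)-octa-2,4-dienoic acid | CCC/C=C/C=C/C(=O)O | intermediate
18 | tert-butyl (2S,3R,4aS,5S,8aR)-5-[(5R)-5-(tert-butyldimethylsilyloxy)octyl]-2-methyl-3-[(2E,4E)-octa-2,4-dienoyloxy]octahydroquinoline-1(2H)-carboxylate | CCC/C=C/C=C/C(=O)O[C@@H]1C[C@H]2[C@@H](CCCC[C@H](O[Si](C)(C)C(C)(C)C)CCC)CCC[C@H]2N(C(=O)OC(C)(C)C)[C@H]1C | intermediate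
19 | lepadin H, (2S,3R,4aS,5S,8aR)-5-[(5R)-5-hydroxyoctyl]-2-methyldecahydroquinolin-3-yl (2E,4E)-octa-2,4-dienoate | CCC/C=C/C=C/C(=O)O[C@@H]1C[C@H]2[C@@H](CCCC[C@H](O)CCC)CCC[C@H]2N[C@H]1C | target

**Step count and risks**
Total: 9 steps. Longest linear sequence: 6 steps (1, 2, 5, 6, 8, 9 or 3, 4, 5, 6, 8, 9).

Step 3 (the proposed new method) is the most likely to fail. The annulation could go through the methyl side of the ketone, and the dynamic kinetic resolution could give low cis selectivity or low ee, which would carry through as diastereomers once the enantiopure side chain is attached. The fallback sets out from 5 and 6 and comes back at 8. The Friedländer condensation is run alone (Mg(OTf)2, toluene, 80 °C) and 7 is isolated. 7 is reduced with Hantzsch ester and achiral diphenyl phosphate to the racemic cis acetate, that is 8 mixed with its enantiomer (2R,3R)-5-bromo-2-methyl-1,2,3,4-tetrahydroquinolin-3-yl acetate F1. Preparative chromatography on a chiral stationary phase then delivers 8.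

Step 6 may give incomplete facial selectivity, or partly lose the all-cis relationship through desorbed cyclohexene intermediates. The fallback sets out from 8 and comes back at 13, and replaces allylic-strain control in the carbamate by hydrogenation of the unprotected, protonated amine. 8 is coupled with 10 (Pd(dppf)Cl2, K3PO4, THF/H2O) to (2S,3S)-5-[(5R)-5-(tert-butyldimethylsilyloxy)octyl]-2-methyl-1,2,3,4-tetrahydroquinolin-3-yl acetate F2. Methanolysis gives (2S,3S)-5-[(5R)-5-(tert-butyldimethylsilyloxy)octyl]-2-methyl-1,2,3,4-tetrahydroquinolin-3-ol F3. F3 is hydrogenated as its acetate salt (H2, PtO2, AcOH), with adsorption anti to the cis C2/C3 substituents, to (2S,3S,4aS,5S,8aR)-5-[(5R)-5-(tert-butyldimethylsilyloxy)octyl]-2-methyldecahydroquinolin-3-ol F4. N-Boc protection of the aliphatic amine (Boc2O, MeOH, 50 °C) gives 13.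

Step 8 may be slow at the hindered C3 with the weakly acidic dienoic acid, giving elimination or recovered alcohol. The fallback sets out from 13 and comes back at 18, and decouples inversion from ester formation. Mitsunobu reaction with the more acidic 4-nitrobenzoic acid gives tert-butyl (2S,3R,4aS,5S,8aR)-5-[(5R)-5-(tert-butyldimethylsilyloxy)octyl]-2-methyl-3-(4-nitrobenzoyloxy)octahydroquinoline-1(2H)-carboxylate F5. K2CO3 in MeOH gives the inverted alcohol tert-butyl (2S,3R,4aS,5S,8aR)-5-[(5R)-5-(tert-butyldimethylsilyloxy)octyl]-3-hydroxy-2-methyloctahydroquinoline-1(2H)-carboxylate F6. Carbodiimide acylation of F6 with 17 (N-(3-dimethylaminopropyl)-N'-ethylcarbodiimide hydrochloride, 4-(dimethylamino)pyridine, CH2Cl2) gives 18 with retention.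

**Further compounds**
F1 | step 3 | (2R,3R)-5-bromo-2-methyl-1,2,3,4-tetrahydroquinolin-3-yl acetate | CC(=O)O[C@@H]1Cc2c(Br)cccc2N[C@@H]1C
F2 | step 6 | (2S,3S)-5-[(5R)-5-(tert-butyldimethylsilyloxy)octyl]-2-methyl-1,2,3,4-tetrahydroquinolin-3-yl acetate | CC(=O)O[C@H]1Cc2c(CCCC[C@H](O[Si](C)(C)C(C)(C)C)CCC)cccc2N[C@H]1C
F3 | step 6 | (2S,3S)-5-[(5R)-5-(tert-butyldimethylsilyloxy)octyl]-2-methyl-1,2,3,4-tetrahydroquinolin-3-ol | O[C@H]1Cc2c(CCCC[C@H](O[Si](C)(C)C(C)(C)C)CCC)cccc2N[C@H]1C
F4 | step 6 | (2S,3S,4aS,5S,8aR)-5-[(5R)-5-(tert-butyldimethylsilyloxy)octyl]-2-methyldecahydroquinolin-3-ol | O[C@H]1C[C@H]2[C@@H](CCCC[C@H](O[Si](C)(C)C(C)(C)C)CCC)CCC[C@H]2N[C@H]1C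
F5 | step 8 | tert-butyl (2S,3R,4aS,5S,8aR)-5-[(5R)-5-(tert-butyldimethylsilyloxy)octyl]-2-methyl-3-(4-nitrobenzoyloxy)octahydroquinoline-1(2H)-carboxylate | O=C(O[C@@H]1C[C@H]2[C@@H](CCCC[C@H](O[Si](C)(C)C(C)(C)C)CCC)CCC[C@H]2N(C(=O)OC(C)(C)C)[C@H]1C)c1ccc(cc1)[N+](=O)[O-]
F6 | step 8 | tert-butyl (2S,3R,4aS,5S,8aR)-5-[(5R)-5-(tert-butyldimethylsilyloxy)octyl]-3-hydroxy-2-methyloctahydroquinoline-1(2H)-carboxylate | O[C@@H]1C[C@H]2[C@@H](CCCC[C@H](O[Si](C)(C)C(C)(C)C)CCC)CCC[C@H]2N(C(=O)OC(C)(C)C)[C@H]1C
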